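## Structural features

The target is tetracyclic: a seven-membered azepine and a five-membered pyrroline share the N4–C9a bond, and a cyclohexene is fused to the pyrroline along C1–C9a and to the azepine through C9. The tetrasubstituted C9=C9a enamine is therefore common to all three rings. A γ-lactone is cis-fused across C11–C12 (O on C11, methyl on C13, carbonyl C14), and a second α-methyl-γ-butyrolactone (C18–C21) hangs from C3. Ethyl at C10, the lactone oxygen at C11 and C13 at C12 are contiguous and all on one face; the quaternary carbinol C1 sits next to C12 with its hydroxyl on the opposite face; C3 carries its substituent trans to O1, and C18/C20 adjoin C3 in the side chain. Fragile groups are the enamine (acid, oxidants), the tertiary carbinol next to the enamine carbon (dehydration with aromatisation of the six-membered ring, acid-induced 1,2-shifts), both lactones (base) and C13, whose methyl lies cis to the C12–C1 bond and can epimerise. The real difficulty is the quaternary carbinol C1 in a fixed relation to C3 on one side and to the C10–C12 triad on the other. The key step exploits the 1,4-relation of C9a (nitrogen-bearing, unsaturated towards C9) and C11 (oxygen-bearing) across the cyclohexene together with the oxygen on C1: this is the pattern of a ring-opened oxanorbornene from a 2-amidofuran (oxygen bridging C9a and C11) and a C1-oxygenated alkene tethered through N4–C3–C2.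

## Logic of the disconnections

**35 ⇒ 34.** The C5 methylene is traced back to a lactam carbonyl. The acyl group on N4 is needed earlier: it makes the aminofuran stable and turns the enamine into a robust enamide for most of the route. The forward step must reduce one amide beside two lactones and leave the new enamine and the tertiary carbinol alone.

**34 ⇒ 33.** The O1–H bond is traced back to a benzyl ether, so that the carbinol is masked during the organometallic steps. The forward step is a hydrogenolysis that must spare the tetrasubstituted enamide.

**33 ⇒ 31 ⇒ 28 + 30.** The side lactone is cut at O–C21 and at C18–C19. This leaves a C3 acyl donor (28) and a three-carbon zinc reagent (30) that brings C20 from the chiral pool. The forward steps are a ketone synthesis that does not touch the fused lactone, and a ketone reduction that must set C18 under control of C3.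

**28 ⇒ 27 ⇒ 25.** These are changes of the C3 carboxyl derivative only. The tert-butyl ester of 25 must be cleaved without protic acid, because a protonated enamide next to the C1 oxygen invites rearrangement.

**25 ⇒ 23.** The lactone C–O bond (O11–C14) and the C11–H bond are cut, giving a C11 ketone flanked by C10 and C12. The forward reduction must deliver hydride to the β face. No equilibration at C10 or C12 is planned: an enolate towards C12 is aligned for β-elimination of the C1 oxygen, and the resulting dienone would aromatise.

**23 ⇒ 20 (key).** C9a–C1 and C11–C12 are cut and the furan is restored (the ketone oxygen becomes the ring oxygen, the C10 hydrogen returns to C11). Two rings and three stereocentres (C1, C10, C12) are traded for a flat furan and an enol ether. The enol ether in 20 must have C2 and C13 cis (E): a suprafacial addition then places C13 trans to O1 as required. The Z isomer (oxygen cis to C13) would give the C12 epimer, which cannot be corrected safely for the reason given above.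

**20 ⇒ 19.** N4–C9a is cut to a secondary amide and a 2-bromofuran. The dienophile is already present as an enol ether and is never carried as a C12=C13 enone. An enone tethered to the amidofuran would itself cycloadd through the four-atom tether, a free amino enone would close by aza-Michael addition, and the β-amido ketone could lose nitrogen by retro-Michael reaction. The forward coupling must tolerate the enol ether and the C3 centre.

**19 ⇒ 10 + 18.** The amide bond N4–C5 is cut into the furan acid and the amino ester; this is the convergent point of the synthesis.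

**18 ⇒ 17 ⇒ 14 + 16.** C1–C2 is cut. The enol ether is made by cross-coupling an alkylzinc reagent (from 15) with a ketene acetal phosphate, not by enolising a ketone. This fixes the position of the double bond (no choice between C2 and C12) and its geometry (set at the ester enolate stage). A conjugate hydride reduction of an enone would give the wrong, Z geometry.

**14 ⇒ 12 ⇒ 11.** The phosphate comes from the ester enolate of 12. C13 is bought as 11 and is not touched again.

**10 ⇒ 9 ⇒ 8 ⇒ 5 + 7 ⇒ 3 ⇒ 1.** The furan acid is cut at C9–C8 (alkyl–furyl coupling) and at C10–ethyl. The C2 bromine is introduced by ipso substitution of a silyl group that a bromine-directed lithiation places next to the future side chain. Direct bromination of a 3,4-dialkylfuran cannot tell the two α positions apart.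

## Other disconnections considered

**Alternative 1:** The cut opens N4–C9a and C9–C9a and contracts the azepine to a four-membered ring by re-forming N4–C7. In the forward step a metal carbenoid generated at C9a from a diazoketone is trapped by the ring nitrogen; the spiro ammonium ylide then undergoes a [2,3] shift through the alkenyl group to give A1.
- In its favour: one operation forms two bonds and both nitrogen rings, driven by release of ring strain. A1 already carries the side lactone and has N4 at the amine level, so no amide has to be deoxygenated at the end; on this point it is better than the chosen plan.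
- Against it: A1 has no carbocycle. The C1–C12 bond must still be made by closing the butenolide onto the C1 ketone, which has to set C1, C12 and C13 with less obvious control. The C7=C8 alkene left by the shift is two positions away from the required C9=C9a enamine. [1,2] shift and C–H insertion can compete, and the outcome at C9/C9a depends on which face of nitrogen is attacked.
- Comparison: structurally it solves the azabicycle and postpones the quaternary carbinol; the chosen plan does the reverse. Mechanistically both rest on a concerted, suprafacial pericyclic event, and are equal there. The stereodefined alkenyl azetidine would probably cost more steps than the two simple fragments used here, so step economy is likely worse, although the end-game would be shorter.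

**Alternative 2:** The cut is at C12–C13 and C1–O. In the forward step the C13 radical from a bromoacetal on O11 adds 5-exo to C12 of a cyclohexenone, and the tertiary α-keto radical at C1 is intercepted by oxygen to give A2.
- In its favour: haloacetal radical cyclisation (Ueno–Stork) is a dependable way to a cis-fused five-membered ring. The C11 oxygen is a control element from the start and is not re-created by reduction, which is better than the chosen plan. The enamine would later arise by simple amine–ketone condensation and the azepine by N-alkylation, so no amide reduction is needed, which is equal or better.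
- Against it: C1 is set by capture of a planar radical, with no secured facial preference. The C13 methyl in such cyclisations tends to the less hindered orientation, whereas the target has it on the hindered side. A2 still lacks both nitrogen rings and needs lactol oxidation, deprotection, condensation, alkylation and the whole side lactone. The cyclohexenone with C9, C10 and C11 must first be made in enantiopure form.
- Comparison: it builds the lactone and carbinol half first and the nitrogen rings last, a stepwise radical process against a concerted one. Each plan has one stereocentre-forming event of uncertain selectivity, so they are equal there. The step count is expected to be higher.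

**Alternative 3:** The cut is at C1–C2. In the forward step SmI2 turns an N4 bromoacetamide into a samarium enolate that adds to the C1 ketone (Reformatsky type) and gives A3.
- In its favour: the reaction is mild, organised by chelation, and forms the hindered bond and the carbinol late. A3 is the complete tetracyclic core. Its C3 lactam carbonyl is a natural handle for attaching the side lactone by partial reduction and vinylogous Mannich addition, which is shorter than the thioester/ketone/reduction sequence of the chosen plan and removes the amide oxygen in the same operation; on both points it is better.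
- Against it: all of the difficult carbocyclic stereochemistry (C10–C13) and the azepine must exist before the key step, which then solves the easiest ring. The substrate is a ketone next to an N-acyl enamine, open to pinacol-type reduction and to β-elimination. C1 must form anti to the C12 substituent, and C3 and C18 are left to substrate control.
- Comparison: on mechanism it uses a well-precedented reaction where the chosen plan relies on an untested dienophile, and is better there. On structure the chosen key step makes two rings and three stereocentres against one ring and one stereocentre. Step economy is probably similar, with the cost moved from the end-game to the preparation of the ketone.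

Key step: step 12

Assumptions (one line each):
- Atom numbers are those of the target (N4; C5–C8; C9=C9a; C1–C3; C10–C14; C18–C21); α is the face of the six-membered ring that carries O11, β the face that carries O1.
- The enol oxygen carries benzyl, not silyl (a protecting-group change): an enol ether with C2 and C13 cis is available regio- and stereospecifically from an ester enolate, and benzyloxy is a poorer leaving group β to the C11 ketone.
- Compounds 15 and 29 are taken as catalogue compounds (15 is otherwise one Appel iodination away from Fmoc-L-serine tert-butyl ester).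

## Route

Step 1
Reactants: 1 3,4-dibromofuran
Product: 3 3-bromo-4-ethylfuran, via (4-bromofuran-3-yl)lithium 2 (not isolated)
Conditions: n-BuLi (1.0 equiv), Et2O, −78 °C; EtOTf, −78 to −20 °C
Reagents that add atoms: ethyl trifluoromethanesulfonate, CCOS(=O)(=O)C(F)(F)F
Why: Halogen–lithium exchange of one of two equivalent bromides; the β-furyllithium keeps its position at −78 °C and the triflate is reactive enough to ethylate it before it isomerises.

Step 2
Reactants: 3 3-bromo-4-ethylfuran
Product: 5 (3-bromo-4-ethylfuran-2-yl)trimethylsilane, via (3-bromo-4-ethylfuran-2-yl)lithium 4 (not isolated)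
Conditions: LDA (1.1 equiv), THF, −78 °C; TMSCl
Reagents that add atoms: chlorotrimethylsilane, C[Si](C)(C)Cl
Why: Directed deprotonation: the α-hydrogen flanked by the ring oxygen and the C–Br bond is the most acidic and the amide base does not exchange bromine; the silyl group marks the α position next to the future side chain.

Step 3
Reactants: 5 (3-bromo-4-ethylfuran-2-yl)trimethylsilane, 6 ethyl 4-bromobutanoate
Product: 8 ethyl 4-[4-ethyl-2-(trimethylsilyl)furan-3-yl]butanoate, via (4-ethoxy-4-oxobutyl)zinc bromide 7 (not isolated)
Conditions: 6, Zn dust, LiCl, THF, 40 °C; then 5, Pd(OAc)2 (2 mol%), SPhos (4 mol%), THF, 50 °C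
Reagents that add atoms: none
Why: Negishi coupling of a primary alkylzinc with a hindered β-bromofuran; the biarylphosphine favours reductive elimination over β-hydride loss, and the ester and the C–Si bond are inert to the zinc reagent.

Step 4
Reactants: 8 ethyl 4-[4-ethyl-2-(trimethylsilyl)furan-3-yl]butanoate
Product: 9 ethyl 4-(2-bromo-4-ethylfuran-3-yl)butanoate
Conditions: NBS (1.0 equiv), DMF, −20 to 0 °C, dark
Reagents that add atoms: N-bromosuccinimide, O=C1CCC(=O)N1Br
Why: Electrophilic ipso-bromodesilylation; the β-silicon effect should make attack at the silylated α carbon faster than substitution at the free C–H, so the bromine ends up next to the butanoate chain only.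

Step 5
Reactants: 9 ethyl 4-(2-bromo-4-ethylfuran-3-yl)butanoate
Product: 10 4-(2-bromo-4-ethylfuran-3-yl)butanoic acid
Conditions: LiOH·H2O, THF/H2O, 0 °C to rt; then 1 M HCl to pH 3 at 0 °C
Reagents that add atoms: lithium hydroxide, [Li+].[OH-]
Why: Ester saponification; cold, brief acidification protects the acid-sensitive bromofuran.

Step 6
Reactants: 11 (S)-2-methylbutanedioic acid
Product: 12 dibenzyl (2S)-2-methylbutanedioate
Conditions: BnOH (2.5 equiv), TsOH·H2O (5 mol%), toluene, reflux, Dean–Stark
Reagents that add atoms: benzyl alcohol, OCc1ccccc1
Why: Fischer esterification under acid catalysis leaves the C13 centre untouched; the C1 benzyl group will become the O1 protecting group and the C14 benzyl ester is lost later on lactonisation.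

Step 7
Reactants: 12 dibenzyl (2S)-2-methylbutanedioate
Product: 14 benzyl (2S,3Z)-4-(benzyloxy)-4-[(diphenoxyphosphoryl)oxy]-2-methylbut-3-enoate, via lithium ester enolate 13 (not isolated)
Conditions: LDA (1.05 equiv), THF/DMPU 4:1, −78 °C; (PhO)2P(O)Cl, −78 to −40 °C
Reagents that add atoms: diphenyl chlorophosphate, O=P(Cl)(Oc1ccccc1)Oc1ccccc1
Why: Kinetic deprotonation should occur at the methylene and not at the tertiary C13–H; in the dipolar cosolvent the enolate with O–Li cis to C13 predominates, and O-phosphorylation fixes this geometry in the ketene acetal phosphate.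

Step 8
Reactants: 15 tert-butyl (2R)-2-(Fmoc-amino)-3-iodopropanoate, 14 benzyl (2S,3Z)-4-(benzyloxy)-4-[(diphenoxyphosphoryl)oxy]-2-methylbut-3-enoate
Product: 17 7-benzyl 1-tert-butyl (2S,4E,6S)-4-(benzyloxy)-2-(Fmoc-amino)-6-methylhept-4-enedioate, via alkylzinc iodide 16 (not isolated)
Conditions: 15, Zn dust (I2-activated), DMF, rt; then 14, Pd2(dba)3 (2.5 mol%), SPhos (10 mol%), DMF, 45 °C
Reagents that add atoms: none
Why: Zinc insertion gives a β-amino alkylzinc stabilised by internal coordination; Negishi coupling of ketene acetal phosphates with alkylzincs goes with retention, so C2 ends cis to C13 and the enol ether is formed at one position and with one geometry without enolising any ketone.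

Step 9
Reactants: 17 7-benzyl 1-tert-butyl (2S,4E,6S)-4-(benzyloxy)-2-(Fmoc-amino)-6-methylhept-4-enedioate
Product: 18 7-benzyl 1-tert-butyl (2S,4E,6S)-2-amino-4-(benzyloxy)-6-methylhept-4-enedioate
Conditions: piperidine (20% v/v), DMF, rt; concentrate cold, use at once
Reagents that add atoms: none
Why: Base-induced E1cB cleavage of the fluorenylmethyl carbamate; no acid is used, so the enol ether survives, and immediate use avoids slow lactamisation onto the C14 ester.

Step 10
Reactants: 10 4-(2-bromo-4-ethylfuran-3-yl)butanoic acid, 18 7-benzyl 1-tert-butyl (2S,4E,6S)-2-amino-4-(benzyloxy)-6-methylhept-4-enedioate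
Product: 19 7-benzyl 1-tert-butyl (2S,4E,6S)-4-(benzyloxy)-2-[4-(2-bromo-4-ethylfuran-3-yl)butanamido]-6-methylhept-4-enedioate
Conditions: EDC·HCl (1.3 equiv), HOBt (0.2 equiv), CH2Cl2, 0 °C to rt
Reagents that add atoms: none
Why: Carbodiimide amide coupling under near-neutral conditions; the primary amine acylates faster than any side reaction and the amino ester centre is not at risk because the acid partner has no α-stereocentre.

Step 11
Reactants: 19 7-benzyl 1-tert-butyl (2S,4E,6S)-4-(benzyloxy)-2-[4-(2-bromo-4-ethylfuran-3-yl)butanamido]-6-methylhept-4-enedioate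
Product: 20 7-benzyl 1-tert-butyl (2S,4E,6S)-4-(benzyloxy)-2-(3-ethyl-7-oxo-4,5,6,7-tetrahydro-8H-furo[2,3-b]azepin-8-yl)-6-methylhept-4-enedioate
Conditions: CuI (15 mol%), N,N′-dimethylethylenediamine (30 mol%), K3PO4 (2 equiv), toluene, 90 °C
Reagents that add atoms: none
Why: Intramolecular Goldberg amidation closes the seven-membered lactam on the 2-bromofuran; copper/diamine amidation of 2-bromofurans is established, and the weak heterogeneous base in toluene should leave the enol ether, the esters and C3 unchanged below the onset of the cycloaddition.

Step 12
Reactants: 20 7-benzyl 1-tert-butyl (2S,4E,6S)-4-(benzyloxy)-2-(3-ethyl-7-oxo-4,5,6,7-tetrahydro-8H-furo[2,3-b]azepin-8-yl)-6-methylhept-4-enedioate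
Product: 23 (1S,3S,10R,12S,13S)-tricyclic enamide C11 ketone with C1 benzyl ether, via oxanorbornene cycloadduct 21 (not isolated), via alkoxide–acyliminium zwitterion 22 (not isolated)
Conditions: toluene (0.01 M, degassed), BHT (0.1 equiv), 2,6-lutidine (0.2 equiv), sealed tube, 165 °C
Reagents that add atoms: none
Why: Proposed new method: the closest known reaction is the thermal intramolecular [4+2] cycloaddition of 2-amidofurans with tethered unactivated alkenes followed by nitrogen-assisted opening of the oxygen bridge; an enol ether has not been used as the 2π partner, so the irreversible ring opening must pull an electronically unfavourable cycloaddition forward. The furan carbons C9a and C11 add suprafacially to C1=C12 to give 21; this closes the pyrroline (bond C9a–C1, five-membered ring through the tether N4–C3–C2, which can only span the position syn to the oxygen bridge) and the carbocycle (bond C11–C12, six-membered ring formed by the cycloaddition itself). The lone pair of the lactam nitrogen then expels the C9a–O bond to give 22, and a suprafacial 1,2-shift of the C11 hydrogen to C10, the γ position of the conjugated acyliminium, delivers the ketone and the C9=C9a enamide. C1 is controlled by C3: allylic 1,3-strain with the lactam carbonyl keeps the C3–H in the amide plane and the tert-butyl ester pseudoaxial on the outer face of the forming pyrroline, so the enol ether should reach the furan face that puts the benzyloxy group (necessarily anti to the bridge) trans to the ester. C12 follows from the E geometry of the enol ether (C13 syn to the bridge, hence trans to O1). C10 follows from the face of C11 that carries the migrating hydrogen (anti to the former bridge oxygen, hence ethyl cis to the C12 chain). The step needs facial selectivity (C3 ester), retention of alkene geometry (concerted addition) and ring opening without loss of benzyl alcohol (neutral buffered medium, poor leaving group); C3 and C13 are spectators.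

Step 13
Reactants: 23 (1S,3S,10R,12S,13S)-tricyclic enamide C11 ketone with C1 benzyl ether
Product: 25 (1S,3S,10R,11R,12R,13S)-fused γ-lactone with C1 benzyl ether and C3 tert-butyl ester, via C11 hydroxy ester 24 (not isolated)
Conditions: NaBH4 (1.5 equiv), CeCl3·7H2O (1.2 equiv), MeOH/THF, −78 to −40 °C; AcOH quench; then toluene, AcOH (cat.), 50 °C
Reagents that add atoms: none
Why: Luche-type borohydride reduction; hydride should enter from the β face, anti to the ethyl group and the C12 chain that flank the carbonyl on the α face, and the resulting 11α-alcohol, cis to the C12 chain, closes the cis-fused lactone with loss of benzyl alcohol. The cold, cerium-buffered medium avoids the C12 enolate and leaves C13 alone.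

Step 14
Reactants: 25 (1S,3S,10R,11R,12R,13S)-fused γ-lactone with C1 benzyl ether and C3 tert-butyl ester
Product: 27 C3 carboxylic acid, via trimethylsilyl ester 26 (not isolated)
Conditions: TMSOTf (3 equiv), 2,6-lutidine (4 equiv), CH2Cl2, 0 °C to rt; then pH 4 buffer
Reagents that add atoms: none
Why: Silyl triflate with a hindered base cleaves the tert-butyl ester through the silyl ester with loss of isobutene and without protic acid, so the enamide is not protonated and the C1 ether, the lactone and C13 are not put at risk.

Step 15
Reactants: 27 C3 carboxylic acid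
Product: 28 C3 S-ethyl thioester
Conditions: EtSH (3 equiv), EDC·HCl (1.5 equiv), DMAP (0.1 equiv), CH2Cl2, 0 °C
Reagents that add atoms: ethanethiol, CCS
Why: Steglich-type thioesterification; low temperature and catalytic DMAP keep the activated N-acyl amino acid from epimerising at C3, and the lactone is inert.

Step 16
Reactants: 28 C3 S-ethyl thioester, 29 methyl (2R)-3-bromo-2-methylpropanoate
Product: 31 C3 γ-keto ester (C18 ketone), via zinc homoenolate 30 (not isolated)
Conditions: 29, Zn dust, LiCl, THF, 40 °C; then 28, PdCl2(PPh3)2 (10 mol%), toluene/THF, rt
Reagents that add atoms: none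
Why: Fukuyama coupling of a thioester with a functionalised alkylzinc gives the ketone under neutral conditions that tolerate lactone, lactam and ether; C20 comes from the chiral pool and its centre, β to zinc, is configurationally safe.

Step 17
Reactants: 31 C3 γ-keto ester (C18 ketone)
Product: 33 bis-lactone lactam with C1 benzyl ether, via lithium C18 alkoxide 32 (not isolated)
Conditions: L-Selectride (1.2 equiv), THF, −78 °C; warm to −20 °C; AcOH quench
Reagents that add atoms: none
Why: The bulky hydride should add under Felkin–Anh control with N4 perpendicular and anti to the nucleophile, giving the syn amino alcohol (18S); the alkoxide then lactonises onto the methyl ester on warming, and the low temperature spares the fused lactone and C20.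

Step 18
Reactants: 33 bis-lactone lactam with C1 benzyl ether
Product: 34 bis-lactone lactam with free C1 hydroxyl
Conditions: H2 (3 atm), Pd(OH)2/C, EtOAc/EtOH, rt
Reagents that add atoms: none
Why: Hydrogenolysis of the benzylic C–O bond; the tetrasubstituted, acylated enamide is not expected to be hydrogenated, and the lactones are stable under neutral conditions.

Step 19
Reactants: 34 bis-lactone lactam with free C1 hydroxyl
Product: 35 target CNP0179500.1
Conditions: RhH(CO)(PPh3)3 (5 mol%), Ph2SiH2 (4 equiv), THF, rt; then NH4F, MeOH
Reagents that add atoms: none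
Why: Rhodium hydride-catalysed hydrosilylation reduces tertiary amides to amines at room temperature and leaves esters and lactones alone; no Brønsted acid is present, so the new enamine is not reduced through its iminium and the carbinol is not exposed to rearrangement, and the fluoride work-up cleaves any O–Si bond formed at O1.

## Compound list

1 | 3,4-dibromofuran | Brc1cocc1Br | starting material
2 | (4-bromofuran-3-yl)lithium | [Li]c1cocc1Br | intermediate (not isolated)
3 | 3-bromo-4-ethylfuran | CCc1cocc1Br | intermediate
4 | (3-bromo-4-ethylfuran-2-yl)lithium | CCc1coc([Li])c1Br | intermediate (not isolated)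
5 | (3-bromo-4-ethylfuran-2-yl)trimethylsilane | CCc1coc([Si](C)(C)C)c1Br | intermediate
6 | ethyl 4-bromobutanoate | CCOC(=O)CCCBr | starting material
7 | (4-ethoxy-4-oxobutyl)zinc bromide | CCOC(=O)CCC[Zn]Br | intermediate (not isolated)
8 | ethyl 4-[4-ethyl-2-(trimethylsilyl)furan-3-yl]butanoate | CCOC(=O)CCCc1c(CC)coc1[Si](C)(C)C | intermediate
9 | ethyl 4-(2-bromo-4-ethylfuran-3-yl)butanoate | CCOC(=O)CCCc1c(CC)coc1Br | intermediate
10 | 4-(2-bromo-4-ethylfuran-3-yl)butanoic acid | OC(=O)CCCc1c(CC)coc1Br | intermediate
11 | (S)-2-methylbutanedioic acid ((S)-methylsuccinic acid) | OC(=O)C[C@H](C)C(=O)O | starting material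
12 | dibenzyl (2S)-2-methylbutanedioate | O=C(OCc1ccccc1)C[C@H](C)C(=O)OCc1ccccc1 | intermediate
13 | lithium enolate of 12 at the methylene, O–Li cis to C13 | [Li]O/C(OCc1ccccc1)=C\[C@H](C)C(=O)OCc1ccccc1 | intermediate (not isolated)
14 | benzyl (2S,3Z)-4-(benzyloxy)-4-[(diphenoxyphosphoryl)oxy]-2-methylbut-3-enoate (phosphate oxygen cis to C13) | O=P(Oc1ccccc1)(Oc1ccccc1)O/C(OCc1ccccc1)=C\[C@H](C)C(=O)OCc1ccccc1 | intermediate
15 | tert-butyl (2R)-2-{[(9H-fluoren-9-ylmethoxy)carbonyl]amino}-3-iodopropanoate (Fmoc-3-iodo-L-alanine tert-butyl ester) | CC(C)(C)OC(=O)[C@H](CI)NC(=O)OCC1c2ccccc2-c2ccccc12 | starting material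
16 | alkylzinc iodide from 15 (zinc on C2) | CC(C)(C)OC(=O)[C@H](C[Zn]I)NC(=O)OCC1c2ccccc2-c2ccccc12 | intermediate (not isolated)
17 | 7-benzyl 1-tert-butyl (2S,4E,6S)-4-(benzyloxy)-2-{[(9H-fluoren-9-ylmethoxy)carbonyl]amino}-6-methylhept-4-enedioate (C2 and C13 cis on the enol ether) | CC(C)(C)OC(=O)[C@H](C/C(OCc1ccccc1)=C\[C@H](C)C(=O)OCc1ccccc1)NC(=O)OCC1c2ccccc2-c2ccccc12 | intermediate
18 | 7-benzyl 1-tert-butyl (2S,4E,6S)-2-amino-4-(benzyloxy)-6-methylhept-4-enedioate | CC(C)(C)OC(=O)[C@H](C/C(OCc1ccccc1)=C\[C@H](C)C(=O)OCc1ccccc1)N | intermediate
19 | 7-benzyl 1-tert-butyl (2S,4E,6S)-4-(benzyloxy)-2-[4-(2-bromo-4-ethylfuran-3-yl)butanamido]-6-methylhept-4-enedioate | CCc1coc(Br)c1CCCC(=O)N[C@H](C(=O)OC(C)(C)C)C/C(OCc1ccccc1)=C\[C@H](C)C(=O)OCc1ccccc1 | intermediate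
20 | 7-benzyl 1-tert-butyl (2S,4E,6S)-4-(benzyloxy)-2-(3-ethyl-7-oxo-4,5,6,7-tetrahydro-8H-furo[2,3-b]azepin-8-yl)-6-methylhept-4-enedioate (precursor of the key step) | CCc1coc2c1CCCC(=O)N2[C@H](C(=O)OC(C)(C)C)C/C(OCc1ccccc1)=C\[C@H](C)C(=O)OCc1ccccc1 | intermediate
21 | oxanorbornene cycloadduct: oxygen bridging C9a and C11, C9=C10 alkene, benzyloxy on C1 anti to the bridge, C2 and C13 syn to it | CCC1=C2CCCC(=O)N3[C@H](C(=O)OC(C)(C)C)C[C@]4(OCc5ccccc5)[C@H]([C@H](C)C(=O)OCc5ccccc5)[C@@H]1O[C@]234 | intermediate (not isolated)
22 | zwitterion: C11 alkoxide (α), N4=C9a acyliminium, C9=C10 alkene | CCC1=C2CCCC(=O)[N+]3=C2[C@](OCc2ccccc2)(C[C@H]3C(=O)OC(C)(C)C)[C@H]([C@H](C)C(=O)OCc2ccccc2)[C@@H]1[O-] | intermediate (not isolated)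
23 | tert-butyl (1S,3S,10R,12S)-1-(benzyloxy)-12-[(2S)-1-(benzyloxy)-1-oxopropan-2-yl]-10-ethyl-5,11-dioxo tricyclic C9=C9a enamide 3-carboxylate (azepino[3,2,1-hi]indole core, target numbering; product of the key step) | CC[C@@H]1C2=C3N(C(=O)CCC2)[C@H](C(=O)OC(C)(C)C)C[C@]3(OCc2ccccc2)[C@H]([C@H](C)C(=O)OCc2ccccc2)C1=O | intermediate
24 | (11R)-11α-hydroxy derivative of 23 (hydroxy benzyl ester, OH cis to the C12 chain) | CC[C@@H]1C2=C3N(C(=O)CCC2)[C@H](C(=O)OC(C)(C)C)C[C@]3(OCc2ccccc2)[C@H]([C@H](C)C(=O)OCc2ccccc2)[C@@H]1O | intermediate (not isolated)
25 | tert-butyl (1S,3S,10R,11R,12R,13S)-1-(benzyloxy)-10-ethyl-13-methyl-5-oxo tetracyclic lactone 3-carboxylate (cis-fused O11–C14 γ-lactone, C9=C9a enamide) | CC[C@@H]1C2=C3N(C(=O)CCC2)[C@H](C(=O)OC(C)(C)C)C[C@]3(OCc2ccccc2)[C@H]2[C@@H]1OC(=O)[C@H]2C | intermediate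
26 | trimethylsilyl ester corresponding to 25 | CC[C@@H]1C2=C3N(C(=O)CCC2)[C@H](C(=O)O[Si](C)(C)C)C[C@]3(OCc2ccccc2)[C@H]2[C@@H]1OC(=O)[C@H]2C | intermediate (not isolated)
27 | C3 carboxylic acid corresponding to 25 | CC[C@@H]1C2=C3N(C(=O)CCC2)[C@H](C(=O)O)C[C@]3(OCc2ccccc2)[C@H]2[C@@H]1OC(=O)[C@H]2C | intermediate
28 | C3 S-ethyl thioester corresponding to 27 | CC[C@@H]1C2=C3N(C(=O)CCC2)[C@H](C(=O)SCC)C[C@]3(OCc2ccccc2)[C@H]2[C@@H]1OC(=O)[C@H]2C | intermediate
29 | methyl (2R)-3-bromo-2-methylpropanoate | BrC[C@H](C)C(=O)OC | starting material
30 | [(2R)-3-methoxy-2-methyl-3-oxopropyl]zinc bromide | Br[Zn]C[C@H](C)C(=O)OC | intermediate (not isolated)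
31 | C18 ketone: C3 bears C(=O)–CH2–(S)-CH(CH3)–CO2CH3 (20S); rest as 25 | CC[C@@H]1C2=C3N(C(=O)CCC2)[C@H](C(=O)C[C@H](C)C(=O)OC)C[C@]3(OCc2ccccc2)[C@H]2[C@@H]1OC(=O)[C@H]2C | intermediate
32 | lithium (18S)-alkoxide of the hydroxy ester from 31 | CC[C@@H]1C2=C3N(C(=O)CCC2)[C@H]([C@@H]([O-])C[C@H](C)C(=O)OC)C[C@]3(OCc2ccccc2)[C@H]2[C@@H]1OC(=O)[C@H]2C.[Li+] | intermediate (not isolated)
33 | (1S,3S,10R,11R,12R,13S,18S,20S)-1-O-benzyl-5-oxo derivative of the target (both lactones, C5 lactam) | CC[C@@H]1C2=C3N(C(=O)CCC2)[C@H]([C@@H]2C[C@H](C)C(=O)O2)C[C@]3(OCc2ccccc2)[C@H]2[C@@H]1OC(=O)[C@H]2C | intermediate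
34 | (1S,3S,10R,11R,12R,13S,18S,20S)-5-oxo derivative of the target (free C1 hydroxyl, C5 lactam) | CC[C@@H]1C2=C3N(C(=O)CCC2)[C@H]([C@@H]2C[C@H](C)C(=O)O2)C[C@]3(O)[C@H]2[C@@H]1OC(=O)[C@H]2C | intermediate
35 | CNP0179500.1, (1S,3S,10R,11R,12R,13S,18S,20S) | CC[C@@H]1C2=C3N(CCCC2)[C@H]([C@@H]2C[C@H](C)C(=O)O2)C[C@]3(O)[C@H]2[C@@H]1OC(=O)[C@H]2C | target

## Step count and least certain steps

Total: 19 steps. Longest linear sequence: 15 steps (steps 1–5 and 10–19, from 1).

**Step 12 (key step, Proposed new method).** The cycloaddition may be too slow: an electron-rich, trisubstituted enol ether on an electron-rich diene. Thermal decomposition of the amidofuran, loss of benzyl alcohol from the β-benzyloxy ketone with aromatisation, or erosion of facial selectivity at high temperature could then take over. The fallback uses only precedented reaction types and lowers the temperature by activating the diene.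
- It sets out from 9. Electrophilic sulfenylation of the free furan α position (MeSCl from dimethyl disulfide and sulfuryl chloride, CH2Cl2, −78 °C) would give ethyl 4-[2-bromo-4-ethyl-5-(methylsulfanyl)furan-3-yl]butanoate F1.
- Saponification gives the acid F2, carbodiimide coupling with 18 gives the amide F3, and copper-catalysed ring closure gives the 2-methylsulfanyl-5-amidofuran F4.
- Furans of this type are the most reactive dienes of the reaction family and cyclise at or slightly above room temperature. The sulfur substituent migrates in place of hydrogen (1,2-thio shift) to give the C10 methylsulfanyl ketone F5.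
- Reductive desulfenylation (aluminium amalgam or SmI2, THF/MeOH) then leads back to 23.

**Step 11.** C–N bond formation with the hindered secondary amide may be slow, so that protodebromination, epimerisation at C3 or premature cycloaddition intervene. The fallback changes the order of events so that the coupling is done on a simple substrate.
- It sets out from 10, which is coupled with O-TBS-L-serine tert-butyl ester to give the amide F6.
- Copper-catalysed closure gives the N-furyl lactam F7, fluoride gives the alcohol F8, and CBr4/PPh3 gives the bromide F9.
- Zinc insertion gives the alkylzinc F10, whose Negishi coupling with 14 returns to the route at 20.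

**Step 4.** Substitution at the free α C–H, or over-bromination, may compete with ipso attack. The fallback replaces silicon by boron, whose replacement is strictly ipso.
- It sets out from 3. The lithio species 4 is quenched with 2-isopropoxy-4,4,5,5-tetramethyl-1,3,2-dioxaborolane to give the boronate F11.
- Negishi coupling with 7 gives the boronate ester F12, and copper(II) bromide in aqueous methanol (bromodeboronation) returns to the route at 9.

**Step 13.** Hydride may be delivered from the α face (the C1 benzyloxy group shields the β face from a 1,3-position), or enolisation towards C12 may lead to β-elimination. The fallback inverts C11 instead of forming it directly.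
- It sets out from 23. The C11 epimeric alcohol F13 is taken on by selective hydrogenolysis of the benzyl ester (Pd/C, pyridine-doped, benzyl ether retained) to the hydroxy acid F14.
- Intramolecular Mitsunobu lactonisation closes the lactone with inversion at C11 and returns to the route at 25.

**Step 19.** Chemoselectivity may be incomplete: hydrosilylation of a lactone, or over-reduction of the enamine through its iminium. The fallback goes through the thiolactam.
- It sets out from 33. Lawesson's reagent (toluene, 80 °C) gives the thiolactam F15.
- Raney nickel in ethanol removes sulfur and the benzyl group in one operation and returns to the route at 35.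

## Further compounds

F1 | step 12 | ethyl 4-[2-bromo-4-ethyl-5-(methylsulfanyl)furan-3-yl]butanoate | CCOC(=O)CCCc1c(CC)c(SC)oc1Br
F2 | step 12 | 4-[2-bromo-4-ethyl-5-(methylsulfanyl)furan-3-yl]butanoic acid | OC(=O)CCCc1c(CC)c(SC)oc1Br
F3 | step 12 | amide of F2 with 18 | CCc1c(SC)oc(Br)c1CCCC(=O)N[C@H](C(=O)OC(C)(C)C)C/C(OCc1ccccc1)=C\[C@H](C)C(=O)OCc1ccccc1
F4 | step 12 | 2-(methylsulfanyl) analogue of 20 (sulfur on C11) | CCc1c(SC)oc2c1CCCC(=O)N2[C@H](C(=O)OC(C)(C)C)C/C(OCc1ccccc1)=C\[C@H](C)C(=O)OCc1ccccc1
F5 | step 12 | 10-(methylsulfanyl) analogue of 23 (SMe β, ethyl α) | CC[C@]1(SC)C2=C3N(C(=O)CCC2)[C@H](C(=O)OC(C)(C)C)C[C@]3(OCc2ccccc2)[C@H]([C@H](C)C(=O)OCc2ccccc2)C1=O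
F6 | step 11 | tert-butyl N-[4-(2-bromo-4-ethylfuran-3-yl)butanoyl]-O-(tert-butyldimethylsilyl)-L-serinate | CCc1coc(Br)c1CCCC(=O)N[C@@H](CO[Si](C)(C)C(C)(C)C)C(=O)OC(C)(C)C
F7 | step 11 | tert-butyl (2S)-3-[(tert-butyldimethylsilyl)oxy]-2-(3-ethyl-7-oxo-4,5,6,7-tetrahydro-8H-furo[2,3-b]azepin-8-yl)propanoate | CCc1coc2c1CCCC(=O)N2[C@@H](CO[Si](C)(C)C(C)(C)C)C(=O)OC(C)(C)C
F8 | step 11 | tert-butyl (2S)-2-(3-ethyl-7-oxo-4,5,6,7-tetrahydro-8H-furo[2,3-b]azepin-8-yl)-3-hydroxypropanoate | CCc1coc2c1CCCC(=O)N2[C@@H](CO)C(=O)OC(C)(C)C
F9 | step 11 | tert-butyl (2R)-3-bromo-2-(3-ethyl-7-oxo-4,5,6,7-tetrahydro-8H-furo[2,3-b]azepin-8-yl)propanoate | CCc1coc2c1CCCC(=O)N2[C@@H](CBr)C(=O)OC(C)(C)C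
F10 | step 11 | alkylzinc bromide from F9 | CCc1coc2c1CCCC(=O)N2[C@@H](C[Zn]Br)C(=O)OC(C)(C)C
F11 | step 4 | 2-(3-bromo-4-ethylfuran-2-yl)-4,4,5,5-tetramethyl-1,3,2-dioxaborolane | CCc1coc(B2OC(C)(C)C(C)(C)O2)c1Br
F12 | step 4 | ethyl 4-[4-ethyl-2-(4,4,5,5-tetramethyl-1,3,2-dioxaborolan-2-yl)furan-3-yl]butanoate | CCOC(=O)CCCc1c(CC)coc1B1OC(C)(C)C(C)(C)O1
F13 | step 13 | C11 epimer of 24 (11β-hydroxy benzyl ester) | CC[C@@H]1C2=C3N(C(=O)CCC2)[C@H](C(=O)OC(C)(C)C)C[C@]3(OCc2ccccc2)[C@H]([C@H](C)C(=O)OCc2ccccc2)[C@H]1O
F14 | step 13 | 11β-hydroxy C14 carboxylic acid from F13 | CC[C@@H]1C2=C3N(C(=O)CCC2)[C@H](C(=O)OC(C)(C)C)C[C@]3(OCc2ccccc2)[C@H]([C@H](C)C(=O)O)[C@H]1O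
F15 | step 19 | C5 thiolactam corresponding to 33 | CC[C@@H]1C2=C3N(C(=S)CCC2)[C@H]([C@@H]2C[C@H](C)C(=O)O2)C[C@]3(OCc2ccccc2)[C@H]2[C@@H]1OC(=O)[C@H]2C
A1 | alternative 1 | pyrrolo[1,2-a]azepin-1-one with C7=C8 alkene, butenolide chain on C9 and side lactone on C3 | CC[C@@H]([C@H]1OC(=O)C(C)=C1)[C@H]2C=CCCN3[C@@H]2C(=O)C[C@H]3[C@@H]4C[C@H](C)C(=O)O4
A2 | alternative 2 | cis-fused lactol ethyl ether with C1 hydroxyl, C9a ketone, chlorobutyl chain and Boc-amino ester chain | CC[C@@H]1[C@@H](CCCCCl)C(=O)[C@](O)(C[C@H](NC(=O)OC(C)(C)C)C(=O)OC)[C@H]2[C@@H]1OC(OCC)[C@H]2C
A3 | alternative 3 | tetracyclic C1-hydroxy C3 lactam with fused lactone | CC[C@@H]1C2=C3N(CCCC2)C(=O)C[C@]3(O)[C@H]2[C@@H]1OC(=O)[C@H]2C
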